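Locants used: seven-membered ring C1 (CHOAng beside C7), C2 (CH2), C3 (CHOAng), C4 (C(CH3)CH2OH), C5, C6, C7; cyclobutane C5 (H), C6 (H), C7 (CH3), C8 (H); ring A = C6–C11(=O)–C10H2–C9H(CH3)–C8.
Cuts, in retrosynthetic order: the two angelates and the C1/C3 carbinols; the C9 methyl and the C9–C10 bond of ring A (cuprate, aldol); the cyclobutane bond C7–C8 (enolate/epoxide); then C2–C3 and C5–C6 together, which opens the seven-membered ring to a dienone and an acryloylsilane.
Enabling feature: in the seven-membered ring the CH2 C2 lies between two oxygenated carbons (C1, C3), each flanked by a carbon that ends quaternary (C7, C4), and C5–C6 is a cis CH–CH pair. This is the retron of a Brook-rearrangement-mediated [3+4] annulation, which also leaves C7 as a regiodefined enolate and C4 as a silyl enol ether.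
Forward order of rings: seven-membered ring (step 5), cyclobutane (step 11), ring A (step 13); the esters last.
Stereochemistry: C5/C6 cis from the two E alkenes through a boat oxy-Cope; absolute series from (R)-glyceraldehyde acetonide, whose centre becomes C8 with inversion; C4 by attack anti to the C5 substituent; C3–OH and C1–OH by two hydroxyl-directed hydride deliveries; C7/C8 by the ring closure; C9 by cuprate addition anti to the C7 methyl.

Key step: step 5

Remark: the dioxolane centre is not expected to steer the facial sense of the annulation, so two diastereomers (same dioxolane centre, opposite C5/C6 configuration) should form in step 5; they are separated by chromatography and only the one drawn is carried on.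

Step 1
Reactants: 1 methacrolein; 2 3-(triphenylphosphoranylidene)butan-2-one
Product: 3 (3E)-3,5-dimethylhexa-3,5-dien-2-one
Conditions: toluene, 80 °C
Reagents that add atoms: none
Why: Wittig olefination with a stabilised keto ylide should give the E trisubstituted enone (acetyl trans to isopropenyl), the geometry needed for the cis outcome of step 5.

Step 2
Reactants: 4 prop-1-ynylmagnesium bromide; 5 tert-butyldimethylsilyl chloride
Product: 6 tert-butyldimethyl(prop-1-ynyl)silane
Conditions: THF, 0 → 60 °C
Reagents that add atoms: none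
Why: C-silylation of an alkynyl Grignard reagent is a standard entry to 1-silylalkynes.

Step 3
Reactants: 6 tert-butyldimethyl(prop-1-ynyl)silane
Product: 8 1-(tert-butyldimethylsilyl)propan-1-one, via alkenylborane 7 (not isolated)
Conditions: Cy2BH, THF, 0 °C → rt; Me3NO (anhydrous, 3.3 equiv), THF, 65 °C; H2O
Reagents that add atoms: trimethylamine N-oxide, C[N+](C)(C)[O-]
Why: Hydroboration of a 1-silylalkyne places boron on the silicon-bearing carbon, and amine-oxide oxidation of the alkenylborane gives the acylsilane (hydroboration–oxidation).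

Step 4
Reactants: 8 1-(tert-butyldimethylsilyl)propan-1-one; 9 (R)-2,2-dimethyl-1,3-dioxolane-4-carbaldehyde
Product: 12 (S,E)-1-(tert-butyldimethylsilyl)-3-(2,2-dimethyl-1,3-dioxolan-4-yl)-2-methylprop-2-en-1-one, via lithium aldolate 10 (not isolated), via aldol mesylate 11 (not isolated)
Conditions: LiN(iPr)2, THF, −78 °C; 9, −78 °C; MsCl, −78 → 0 °C; DBU, 0 °C → rt
Reagents that add atoms: none
Why: Aldol addition of the acylsilane enolate followed by mesylation and E1cB elimination should give the E enoyl silane (silylcarbonyl trans to the dioxolane); the dioxolane centre is untouched.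

Step 5
Reactants: 3 (3E)-3,5-dimethylhexa-3,5-dien-2-one; 12 (S,E)-enoyl silane
Product: 16 1-acetoxy-3-(tert-butyldimethylsilyloxy)-4,7-dimethyl-5-[(S)-2,2-dimethyl-1,3-dioxolan-4-yl]-6-isopropenylcyclohepta-1(7),3-diene (5,6-cis), via lithium dienolate 13 (not isolated), via divinylcyclopropanolate 14 (not isolated), via cycloheptadienolate 15 (not isolated)
Conditions: LiN(iPr)2, THF, −80 °C (3 → 13); 12, −80 → −30 °C; Ac2O, −78 → 0 °C
Reagents that add atoms: acetic anhydride, CC(=O)OC(C)=O
Why: The kinetic dienolate 13 adds through its CH2 terminus to the acylsilane carbonyl of 12 (first new bond, C2–C3), the alkoxide triggers a 1,2-Brook silyl shift, and the siloxyallyl anion closes 3-exo-trig onto the ketone to give the cis-1,2-dialkenylcyclopropanolate 14, which undergoes an anionic oxy-Cope rearrangement (second new bond, C5–C6) to enolate 15, trapped on oxygen by Ac2O. The closest known reaction type is the Brook-rearrangement-mediated [3+4] annulation of β-substituted acryloylsilanes with lithium enolates of alkenyl methyl ketones. The seven-membered ring is closed by [3,3] sigmatropic ring expansion of the three-membered ring through a boat transition state, not by end-to-end cyclisation. The two new stereocentres C5 and C6 should come out cis because both alkenes are E and the boat geometry is enforced by the cis-cyclopropane; their absolute sense relative to the dioxolane centre is not controlled, hence the separation stated in the remark. The step needs 1,2- over 1,4-addition (hard lithium enolate, very electrophilic acylsilane carbonyl, −80 °C), kinetic enolisation of 3 at the acetyl methyl (LiN(iPr)2, −80 °C) and retention of the enolate position at C1/C7 (immediate O-acetylation, while the migrated silyl group marks C3/C4 as the other enol derivative). The oxygen β to the transient carbanion is a poor leaving group as part of the acetonide, which is why the diol is carried in this form and not as an epoxide.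

Step 6
Reactants: 16 bis-enol derivative
Product: 17 1-acetoxy-4-(hydroxymethyl)-4,7-dimethyl-5-[(S)-dioxolanyl]-6-isopropenylcyclohept-1(7)-en-3-one (CH2OH trans to the C5 and C6 groups)
Conditions: aq. HCHO (37%), Yb(OTf)3 (10 mol%), THF, rt
Reagents that add atoms: formaldehyde, C=O
Why: Mukaiyama aldol hydroxymethylation in water reacts only at the silyl enol ether (the enol acetate is too weak a nucleophile), and formaldehyde should enter C4 anti to the adjacent C5 dioxolanyl group to set the quaternary centre.

Step 7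
Reactants: 17 β-hydroxy ketone
Product: 18 C3 alcohol (3-OH trans to the 4-CH2OH)
Conditions: Me4NBH(OAc)3, MeCN/AcOH, −30 °C
Reagents that add atoms: none
Why: Evans–Saksena reduction delivers hydride intramolecularly from boron bound to the CH2OH oxygen, so the new C3 hydroxyl should be trans to the hydroxymethyl group.

Step 8
Reactants: 18 diol
Product: 19 di-tert-butylsilylene of 18 (O on C3 and O of the CH2O group)
Conditions: tBu2Si(OTf)2, 2,6-lutidine, CH2Cl2, 0 °C
Reagents that add atoms: di-tert-butylsilyl bis(trifluoromethanesulfonate), CC(C)(C)[Si](OS(=O)(=O)C(F)(F)F)(OS(=O)(=O)C(F)(F)F)C(C)(C)C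
Why: Cyclic silylene protection of the 1,3-diol masks both hydroxyls against the alkoxide chemistry of steps 10 and 11 and should survive acid, ozone and cuprate.

Step 9
Reactants: 19 silylene acetonide
Product: 20 diol (C5 carries (S)-CH(OH)CH2OH)
Conditions: AcOH/H2O (4:1), 40 °C
Reagents that add atoms: water, O
Why: Acid hydrolysis of the terminal isopropylidene acetal; enol acetate and silylene should be stable under these conditions.

Step 10
Reactants: 20 diol
Product: 22 epoxide (C5 carries the (S)-oxiran-2-yl group), via hydroxy tosylate 21 (not isolated)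
Conditions: TsCl, Et3N, Bu2SnO (cat.), CH2Cl2, rt; then NaH, THF, 0 °C
Reagents that add atoms: none
Why: Tin-catalysed selective sulfonylation of the primary hydroxyl of the 1,2-diol and 3-exo-tet closure by the secondary alkoxide should give the terminal epoxide with retention at C8.

Step 11
Reactants: 22 epoxide
Product: 24 bicyclo[4.1.1]octanone (C7–C8 bond closed; C8 carries CH2OH cis to the isopropenyl group on C6), via lithium enolate 23 (not isolated)
Conditions: MeLi (2.2 equiv), THF, −78 → 0 °C; HMPA, 0 → 40 °C; aq. NH4Cl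
Reagents that add atoms: none
Why: Cleavage of the enol acetate with MeLi regenerates the C7 enolate regiospecifically, and its 4-exo-tet attack on the epoxide with inversion at C8 should close the cyclobutane (O-alkylation would need a bridgehead enol ether), making C7 quaternary with the new bond on the face of the C5 side chain.

Step 12
Reactants: 24 bicyclic ketone
Product: 25 methyl ketone (acetyl on C6)
Conditions: O3, CH2Cl2/MeOH, −78 °C; Me2S, −78 °C → rt
Reagents that add atoms: ozone, [O-][O+]=O
Why: Ozonolysis of the 1,1-disubstituted alkene, the only C=C left, unmasks the acetyl group.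

Step 13
Reactants: 25 keto alcohol
Product: 27 tricyclic enone (ring A closed: C6–C11(=O)–C10H=C9H–C8), via keto aldehyde 26 (not isolated)
Conditions: Dess–Martin periodinane, NaHCO3, CH2Cl2, 0 °C → rt; then pyrrolidine, AcOH, toluene, 4 Å MS, 60 °C
Reagents that add atoms: none
Why: Dess–Martin oxidation followed by intramolecular aldol condensation of the acetyl methyl onto the cis-1,3-disposed formyl group should close ring A as the bicyclo[3.1.1]heptenone, with removal of water driving the condensation and the C1 ketone able to form only more strained rings.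

Step 14
Reactants: 27 enone
Product: 28 saturated ketone with C9 methyl (anti to the C7 methyl)
Conditions: Me2CuLi, Et2O, −78 → −30 °C; aq. NH4Cl
Reagents that add atoms: lithium dimethylcuprate, C[Cu-]C.[Li+]
Why: Conjugate addition of the Gilman reagent to the bridged enone from the face of the C5–H bridge, anti to the methyl on the C7 bridge, should set C9 as in the target.

Step 15
Reactants: 28 silylene diketone
Product: 29 diketo diol (3-OH and 4-CH2OH free)
Conditions: HF·pyridine, THF/pyridine, 0 °C → rt
Reagents that add atoms: none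
Why: Fluoride cleavage of the silylene frees the C3 hydroxyl needed to direct the next reduction.

Step 16
Reactants: 29 diketo diol
Product: 30 keto triol (1-OH anti to 3-OH)
Conditions: Me4NBH(OAc)3, MeCN/AcOH, −30 → −10 °C
Reagents that add atoms: none
Why: Evans–Saksena reduction: the C3 hydroxyl delivers hydride to the β-carbonyl C1 to give the anti-1,3-diol, while the ring A ketone, which has no β-hydroxyl, should stay untouched.

Step 17
Reactants: 30 keto triol; 5 tert-butyldimethylsilyl chloride
Product: 31 primary tert-butyldimethylsilyl ether of 30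
Conditions: imidazole, DMF, 0 °C
Reagents that add atoms: none
Why: Silylation should be selective for the primary hydroxyl over the two hindered secondary ones.

Step 18
Reactants: 31 silyl ether diol
Product: 32 1,3-bis-angelate of 31
Conditions: angelic acid, 2,4,6-trichlorobenzoyl chloride, Et3N, toluene, rt; then 31, 80 °C
Reagents that add atoms: angelic acid, C/C=C(/C)C(=O)O
Why: Yamaguchi esterification through the mixed anhydride without nucleophilic catalyst is chosen to acylate hindered alcohols while limiting Z-to-E isomerisation of the angelate.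

Step 19
Reactants: 32 bis-angelate silyl ether
Product: 33 CNP0287707.1
Conditions: HF·pyridine, THF, 0 °C → rt
Reagents that add atoms: none
Why: Fluoride removal of the primary silyl ether; the esters and the ketone should be stable.

Compound list
1 | methacrolein (2-methylprop-2-enal) | CC(=C)C=O | starting material
2 | 3-(triphenylphosphoranylidene)butan-2-one | CC(=O)C(C)=P(c1ccccc1)(c1ccccc1)c1ccccc1 | starting material
3 | (3E)-3,5-dimethylhexa-3,5-dien-2-one | CC(=O)/C(C)=C/C(C)=C | intermediate
4 | prop-1-ynylmagnesium bromide | CC#C[Mg]Br | starting material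
5 | tert-butyldimethylsilyl chloride | CC(C)(C)[Si](C)(C)Cl | starting material
6 | tert-butyldimethyl(prop-1-ynyl)silane | CC#C[Si](C)(C)C(C)(C)C | intermediate
7 | dicyclohexyl[(Z)-1-(tert-butyldimethylsilyl)prop-1-enyl]borane | C/C=C(/B(C1CCCCC1)C1CCCCC1)[Si](C)(C)C(C)(C)C | intermediate
8 | 1-(tert-butyldimethylsilyl)propan-1-one | CCC(=O)[Si](C)(C)C(C)(C)C | intermediate
9 | (R)-2,2-dimethyl-1,3-dioxolane-4-carbaldehyde (glyceraldehyde acetonide) | O=C[C@H]1COC(C)(C)O1 | starting material
10 | lithium 3-(tert-butyldimethylsilyl)-1-(2,2-dimethyl-1,3-dioxolan-4-yl)-2-methyl-3-oxopropan-1-olate (dioxolane centre as in 9; mixture at the two new centres) | CC(C(=O)[Si](C)(C)C(C)(C)C)C(O[Li])[C@H]1COC(C)(C)O1 | intermediate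
11 | methanesulfonate of the aldol corresponding to 10 | CC(C(=O)[Si](C)(C)C(C)(C)C)C(OS(C)(=O)=O)[C@H]1COC(C)(C)O1 | intermediate
12 | (S,E)-1-(tert-butyldimethylsilyl)-3-(2,2-dimethyl-1,3-dioxolan-4-yl)-2-methylprop-2-en-1-one | CC(C)(C)[Si](C)(C)C(=O)/C(C)=C/[C@H]1COC(C)(C)O1 | intermediate
13 | lithium (3E)-3,5-dimethylhexa-1,3,5-trien-2-olate (kinetic dienolate of 3) | C=C(O[Li])/C(C)=C/C(C)=C | intermediate
14 | lithium cis-1,2-dialkenylcyclopropanolate: one ring carbon with OLi and (2E)-4-methylpenta-2,4-dien-2-yl, the next with OTBS and (E)-1-[(S)-2,2-dimethyl-1,3-dioxolan-4-yl]prop-1-en-2-yl (alkenyl groups cis), the third CH2 | CC(C)(C)[Si](C)(C)O[C@]1(/C(C)=C/[C@H]2COC(C)(C)O2)C[C@@]1(O[Li])/C(C)=C/C(C)=C | intermediate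
15 | lithium enolate corresponding to 16 (OLi in place of OAc) | CC(C)(C)[Si](C)(C)OC1=C(C)[C@@H]([C@H]2COC(C)(C)O2)[C@@H](C(C)=C)C(C)=C(O[Li])C1 | intermediate
16 | 1-acetoxy-3-(tert-butyldimethylsilyloxy)-4,7-dimethyl-5-[(S)-2,2-dimethyl-1,3-dioxolan-4-yl]-6-isopropenylcyclohepta-1(7),3-diene, 5,6-cis | CC(C)(C)[Si](C)(C)OC1=C(C)[C@@H]([C@H]2COC(C)(C)O2)[C@@H](C(C)=C)C(C)=C(OC(C)=O)C1 | intermediate
17 | 1-acetoxy-4-(hydroxymethyl)-4,7-dimethyl-5-[(S)-dioxolanyl]-6-isopropenylcyclohept-1(7)-en-3-one, CH2OH trans to the C5 and C6 groups | O=C1CC(OC(C)=O)=C(C)[C@H](C(C)=C)[C@H]([C@H]2COC(C)(C)O2)[C@@]1(C)CO | intermediate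
18 | C3 alcohol of 17, 3-OH trans to the 4-CH2OH | O[C@@H]1CC(OC(C)=O)=C(C)[C@H](C(C)=C)[C@H]([C@H]2COC(C)(C)O2)[C@@]1(C)CO | intermediate
19 | di-tert-butylsilylene of 18 (bridging O on C3 and the CH2O on C4) | CC(C)(C)[Si]3(C(C)(C)C)O[C@@H]1CC(OC(C)=O)=C(C)[C@H](C(C)=C)[C@H]([C@H]2COC(C)(C)O2)[C@@]1(C)CO3 | intermediate
20 | diol from 19: C5 carries (S)-CH(OH)CH2OH | CC(C)(C)[Si]2(C(C)(C)C)O[C@@H]1CC(OC(C)=O)=C(C)[C@H](C(C)=C)[C@H]([C@H](O)CO)[C@@]1(C)CO2 | intermediate
21 | primary p-toluenesulfonate of 20 | CC(C)(C)[Si]2(C(C)(C)C)O[C@@H]1CC(OC(C)=O)=C(C)[C@H](C(C)=C)[C@H]([C@H](O)COS(=O)(=O)c3ccc(C)cc3)[C@@]1(C)CO2 | intermediate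
22 | epoxide: C5 carries the (S)-oxiran-2-yl group | CC(C)(C)[Si]3(C(C)(C)C)O[C@@H]1CC(OC(C)=O)=C(C)[C@H](C(C)=C)[C@H]([C@H]2CO2)[C@@]1(C)CO3 | intermediate
23 | lithium C1(C7) enolate from 22 (OLi in place of OAc) | CC(C)(C)[Si]3(C(C)(C)C)O[C@@H]1CC(O[Li])=C(C)[C@H](C(C)=C)[C@H]([C@H]2CO2)[C@@]1(C)CO3 | intermediate
24 | bicyclo[4.1.1]octan-1-one core: cyclobutane C5–C6–C7–C8 closed; C7 methyl, C6 isopropenyl and C8 CH2OH all on the cyclobutane face opposite the C1–C4 bridge; silylene retained | CC(C)(C)[Si]3(C(C)(C)C)O[C@@H]1CC(=O)[C@]2(C)[C@@H](CO)[C@@H]([C@H]2C(C)=C)[C@@]1(C)CO3 | intermediate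
25 | as 24 with acetyl in place of isopropenyl on C6 | CC(C)(C)[Si]3(C(C)(C)C)O[C@@H]1CC(=O)[C@]2(C)[C@@H](CO)[C@@H]([C@H]2C(C)=O)[C@@]1(C)CO3 | intermediate
26 | as 25 with formyl in place of CH2OH on C8 | CC(C)(C)[Si]3(C(C)(C)C)O[C@@H]1CC(=O)[C@]2(C)[C@@H](C=O)[C@@H]([C@H]2C(C)=O)[C@@]1(C)CO3 | intermediate
27 | tricyclic enone: ring A closed as C6–C11(=O)–C10H=C9H–C8; C1 ketone and silylene retained | CC(C)(C)[Si]4(C(C)(C)C)O[C@@H]1CC(=O)[C@]2(C)[C@@H]3[C@@H]([C@H]2C(=O)C=C3)[C@@]1(C)CO4 | intermediate
28 | as 27 with C9H(CH3)–C10H2; C9 methyl anti to the C7 methyl | CC(C)(C)[Si]4(C(C)(C)C)O[C@@H]1CC(=O)[C@]2(C)[C@@H]3[C@@H]([C@H]2C(=O)C[C@H]3C)[C@@]1(C)CO4 | intermediate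
29 | diketo diol: 28 without the silylene (3-OH, 4-CH2OH) | O[C@@H]1CC(=O)[C@]2(C)[C@@H]3[C@@H]([C@H]2C(=O)C[C@H]3C)[C@@]1(C)CO | intermediate
30 | keto triol: 1-OH anti to 3-OH, 4-CH2OH, ring A ketone | O[C@@H]1C[C@@H](O)[C@]2(C)[C@@H]3[C@@H]([C@H]2C(=O)C[C@H]3C)[C@@]1(C)CO | intermediate
31 | primary tert-butyldimethylsilyl ether of 30 | O[C@@H]1C[C@@H](O)[C@]2(C)[C@@H]3[C@@H]([C@H]2C(=O)C[C@H]3C)[C@@]1(C)CO[Si](C)(C)C(C)(C)C | intermediate
32 | 1,3-bis-angelate of 31 | C/C=C(/C)C(=O)O[C@@H]1C[C@@H](OC(=O)/C(C)=C\C)[C@]2(C)[C@@H]3[C@@H]([C@H]2C(=O)C[C@H]3C)[C@@]1(C)CO[Si](C)(C)C(C)(C)C | intermediate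
33 | CNP0287707.1 (1,3-bis-angelate, 4-hydroxymethyl, ring A ketone) | C/C=C(/C)C(=O)O[C@@H]1C[C@@H](OC(=O)/C(C)=C\C)[C@]2(C)[C@@H]3[C@@H]([C@H]2C(=O)C[C@H]3C)[C@@]1(C)CO | target

Total step count: 19. Longest linear sequence: 18 steps (steps 2 to 19, from 4 and 5 to 33).

Steps most likely to fail

Step 5. The Cope enolate may be acylated on carbon or exchange protons before it is trapped, which would lose the position of the enol double bond on which step 11 depends. The fallback sets out from 3 and 12. The annulation is quenched with aqueous NH4Cl to give the 3-siloxycyclohept-3-enone F1 (mixture at C7). Hydroxymethylation as in step 6 gives the hydroxy 1,3-diketone F2. Evans–Saksena reduction with one equivalent of Me4NBH(OAc)3, which should reach only the carbonyl β to the CH2OH group, gives the diol ketone F3, and silylene protection as in step 8 gives the silylene ketone F4. Acid-catalysed enol acetylation under equilibrating conditions (isopropenyl acetate, TsOH, 60 °C), which favours the more substituted enol acetate, should then give 19, where the route is rejoined.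

Step 11. The hindered tetrasubstituted enolate may open the epoxide too slowly, so that proton transfer from product to enolate scrambles the enolate position, or it may attack the terminal epoxide carbon. The fallback sets out from 20. Tritylation of the primary hydroxyl (TrCl, pyridine) gives the trityl ether F5, and mesylation (MsCl, Et3N) gives the secondary mesylate F6. MeLi then regenerates the enolate, which displaces the sulfonate in a keto sulfonate ring closure (inversion at C8, only one electrophilic carbon) to give the cyclobutane trityl ether F7. Aqueous formic acid removes the trityl group and gives 24.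

Step 13. The aldol equilibrium may be unfavourable for closing the strained bicyclo[3.1.1]heptenone, or condensation may occur through other enolisable positions. The fallback sets out from 24. Dess–Martin oxidation gives the aldehyde F8 with the isopropenyl group still in place. A Me2AlCl-promoted intramolecular carbonyl-ene reaction (CH2Cl2, −78 °C), kinetically controlled and irreversible, joins the formyl carbon C9 to the methylene terminus of the isopropenyl group (C10) and gives the homoallylic alcohol F9 with an exocyclic methylene on C11. Ozonolysis gives the β-hydroxy ketone F10, and mesylation with elimination (MsCl, Et3N; DBU) gives enone 27.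

Further compounds
F1 | step 5 | 3-(tert-butyldimethylsilyloxy)-4,7-dimethyl-5-[(S)-dioxolanyl]-6-isopropenylcyclohept-3-en-1-one, 5,6-cis, mixture at C7 | O=C1CC(O[Si](C)(C)C(C)(C)C)=C(C)[C@@H]([C@H]2COC(C)(C)O2)[C@@H](C(C)=C)C1C
F2 | step 5 | 4-(hydroxymethyl)-4,7-dimethyl-5-[(S)-dioxolanyl]-6-isopropenylcycloheptane-1,3-dione, CH2OH trans to the C5 and C6 groups | O=C1CC(=O)[C@](C)(CO)[C@@H]([C@H]2COC(C)(C)O2)[C@@H](C(C)=C)C1C
F3 | step 5 | C3 alcohol of F2, 3-OH trans to the 4-CH2OH | O=C1C[C@@H](O)[C@](C)(CO)[C@@H]([C@H]2COC(C)(C)O2)[C@@H](C(C)=C)C1C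
F4 | step 5 | di-tert-butylsilylene of F3 (ketone corresponding to enol acetate 19) | O=C1C[C@H]3O[Si](C(C)(C)C)(C(C)(C)C)OC[C@]3(C)[C@@H]([C@H]2COC(C)(C)O2)[C@@H](C(C)=C)C1C
F5 | step 11 | primary trityl ether of 20 | CC(C)(C)[Si]2(C(C)(C)C)O[C@@H]1CC(OC(C)=O)=C(C)[C@H](C(C)=C)[C@H]([C@H](O)COC(c3ccccc3)(c3ccccc3)c3ccccc3)[C@@]1(C)CO2
F6 | step 11 | secondary methanesulfonate of F5 | CC(C)(C)[Si]2(C(C)(C)C)O[C@@H]1CC(OC(C)=O)=C(C)[C@H](C(C)=C)[C@H]([C@H](OS(C)(=O)=O)COC(c3ccccc3)(c3ccccc3)c3ccccc3)[C@@]1(C)CO2
F7 | step 11 | trityl ether of 24 | CC(C)(C)[Si]3(C(C)(C)C)O[C@@H]1CC(=O)[C@]2(C)[C@@H](COC(c4ccccc4)(c4ccccc4)c4ccccc4)[C@@H]([C@H]2C(C)=C)[C@@]1(C)CO3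
F8 | step 13 | aldehyde from 24 (formyl on C8, isopropenyl on C6) | CC(C)(C)[Si]3(C(C)(C)C)O[C@@H]1CC(=O)[C@]2(C)[C@@H](C=O)[C@@H]([C@H]2C(C)=C)[C@@]1(C)CO3
F9 | step 13 | tricyclic homoallylic alcohol: ring A as C6–C11(=CH2)–C10H2–C9H(OH)–C8, mixture at C9 | CC(C)(C)[Si]4(C(C)(C)C)O[C@@H]1CC(=O)[C@]2(C)[C@@H]3[C@@H]([C@H]2C(=C)CC3O)[C@@]1(C)CO4
F10 | step 13 | β-hydroxy ketone: ring A as C6–C11(=O)–C10H2–C9H(OH)–C8 | CC(C)(C)[Si]4(C(C)(C)C)O[C@@H]1CC(=O)[C@]2(C)[C@@H]3[C@@H]([C@H]2C(=O)CC3O)[C@@]1(C)CO4
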